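Each flask here is a neighbour of north, with the same charges and another way of putting them in.

    links + by-product → side product (k1 = 0.0024 /M/s)
    first end groups + second end groups ⇌ links + by-product (K2 = 82, k2 = 0.012 /M/s)

all flasks: time 5.0 h
- north: first end groups 0.10 M; second end groups 0.110 M; everything together at the start
- west: first end groups 0.10 M (fed, over 3.0 h); second end groups 0.110 M; all else is in the flask from the start; the feed brings no volume worth counting
- south-east: first end groups 0.10 M (in portions, 3, over 3.0 h); second end groups 0.110 M; first portion at the start, last at 3.0 h
- north-west: first end groups 0.10 M; second end groups 0.110 M (fed, over 3.0 h); all else is in the flask from the start; the feed brings no volume worth counting

- the flask that comes out highest in share of links in links plus side product, or "all alike" when all lie within 1.5 percentage points (north / west / south-east / north-west / all alike)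
- share of links in links plus side product at the end, north
- share of links in links plus side product at the end, west
- share of links in links plus side product at the end, south-east
- share of links in links plus side product at the end, north-west

Turn the question round: "all alike" would need the way of adding to shift the share at the end by less than 1.5 percentage points. Coupling makes one link and one by-product, and the side step uses one of each, so [links] = [by-product], and once coupling is over 1/[links] grows steadily at the constant of the side step. Falling back we set aside, its constant being 1.46 × 10⁻⁴ /M/s. With the first end groups, the limiting reagent, coupled, the share of links after a time t is 1/(1 + t/τ), where the decay clock τ = 1.16 h is the time in which a full charge of links falls to half. A clock started at once gives 18.8% at the end of the run, and one started when the addition ends gives 36.7%, a gap of 18 points, so we do not expect these flasks alike.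

Now join the ends. In north, coupling takes about 0.231 h, and the clock runs for the rest, which gives 19.5%. In west, the steady feed pushes links towards a balance of 0.0621 M, and a hyperbolic tangent of 1.61 brings them to 0.0573 M when the feed ends; the clock then leaves a share of 28.8%. North-west we count as west. In south-east, portion by portion, links fall to 0.0233 M before the second portion and 0.0327 M before the last, which ends at 30.8%. Both sums take coupling as instant, so we hold them for low, but we commit to the order: south-east, ahead by 2 points.

The forecast gave 24% for north, 37% for west, 35% for south-east and 34% for north-west and named west narrowly, since “its unreacted first end groups lag behind the feed”, a margin it held to be within its uncertainty, where we name another flask.

The flasks give 23.3% for north, 35.0% for west, 37.4% for south-east and 34.3% for north-west, so south-east comes out highest, above our sum. In south-east at 5.00 h, links are made at 0.286 of the rate at which they are used up, and the clock run from the last portion gives 36.7%. Left until 20 h, south-east gives 6.91%, and the same clock from the last portion gives 6.37%.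

The numbers of this flask stand for no real mixture; the rest is arithmetic.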